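Remark: ring atoms are numbered A1 OH, A3 OH, A4 O–B, A5 OH; B1 O–A, B3 OH, B5 OH, B6 O–C; C1 O–B, C3 OH, C4 OH, C5 O–D; D1 O–C, D2 O–E, D3 to D5 OH, D6 H; E1 O–D, E3 to E5 OH. Starting materials 1, 5, 9, 16, 20 and 27 are taken to be purchasable.

## The problem

Pseudopentafuhalol D (34, C30H22O17) is a chain of five benzene rings, A to E, joined only by four diaryl ether oxygens. There are no inter-ring C–C bonds, so the task is to form aryl C–O bonds and to place seventeen oxygens on thirty carbons. Three of the ether oxygens sit on ring carbons that are oxygenated on both sides (A4, B6 and D2), which makes those ethers hard to form by arylating a phenol. The molecule has no stereocentre. The only stereogenic atom on the route is the quaternary carbon of cyclobutenone 12, which is racemic and vanishes when ring D becomes aromatic. The thirteen free hydroxyls form phloroglucinol, pyrogallol and hydroxyquinol arrays that air oxidises to quinones, above all under base, and their rings are C-nucleophiles toward cations. Every hydroxyl therefore stays masked until the last two steps, and the unmasking must avoid oxidants and free benzyl cations. Ring D is the hardest ring: D1 to D5 carry oxygen in an unbroken row and D6 carries hydrogen. That same pattern opens the route: D1 to D4 match the four oxygenated carbons of squaric acid (5), and D5 and D6 match the two carbons of a 1-methoxyvinyl group. A 4-(1-methoxyvinyl)cyclobutenone can thus be expanded to ring D with the flanked D2–O–E ether already in place as a squarate ester.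

## Retrosynthesis

**Unmasking.** Target 34 is traced to its ring D dimethyl ether 33 and then to the fully masked phenol 32, so that only O–alkyl bonds are cut at the end: two methyl ethers by a boron Lewis acid and ten benzyl ethers by hydrogenolysis. Benzyl is used for every hydroxyl that the building blocks bring along, because it survives carbonate at 100 °C and peracid and leaves under neutral conditions. The two methyl ethers are the price of the ring D synthesis and are confined to D4 and D5. The forward steps must cleave twelve alkyl ethers and leave four diaryl ether bonds intact.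

**Ring C hydroxyl.** The C4–OH bond of ring C in 32 is cut back to the formyl group of aldehyde 30 (Baeyer–Villiger transform). A formyl group is preferred to any other precursor of this oxygen because it is the group that activates ring C for both of its ether bonds and is then turned into the hydroxyl in one operation. The forward reaction has to oxidise one aldehyde in the presence of five electron-rich rings.

**C–O–D ether.** Aldehyde 30 is cut at the bond between C5 of ring C and the ether oxygen, giving fluoro aldehyde 29 and phenol 15. The other bond of this ether, D1–O, is not a useful cut, since it would need a leaving group on a pentaoxygenated ring that has no acceptor. Phenol 15 has a single free hydroxyl, flanked on one side only, so the forward substitution has no choice of nucleophilic oxygen.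

**B–O–C ether.** Compound 29 is cut at the bond between C1 of ring C and oxygen, giving AB phenol 26 and difluoride 28, which comes from 27 by benzylation. Both ether carbons of ring C are ortho or para to the same formyl group, so one difluoride serves for both bonds. The order is set so that the phenoxide flanked on both sides (26) meets the open para fluoride and the less hindered phenoxide (15) meets the ortho fluoride. The forward step must distinguish para from ortho fluoride.

**Ring D (key disconnection).** Phenol 15 is opened at the D1–D6 carbon–carbon bond and reclosed between D1 and D4, which leads to cyclobutenone 12. The neighbouring cut, the D2–O–E ether, would require arylation of a hydroxyl flanked on both sides, on a ring whose five oxygens would have to be introduced one by one. The chosen cut removes a whole aromatic ring and leaves every oxygen on a carbon of a four-membered ring or a vinyl group. The forward reaction must open the ring with the methoxy group turning outward and then close the six-membered ring. The oxygen on the quaternary carbon is carried as a methyl ether so that 15 has D1–OH as its only free hydroxyl and cannot be oxidised to a quinone.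

**Cyclobutenone.** Compound 12 is cut between the quaternary carbon and the vinyl carbon, giving squarate diester 8 and 1-methoxyvinyllithium (10), made from methyl vinyl ether (9). This removes the stereocentre and two carbons. The forward addition must choose the carbonyl next to the benzyloxy-bearing carbon.

**Squarate diester.** Diester 8 is cut at its two ester C–O bonds to squaric acid dichloride (6), a benzyloxy group and ring E phenol 4; 6 comes from 5. The D2–O–E ether is thereby made as a substitution on a vinylogous acid chloride, not as an arylation. Phenol 4 comes from aldehyde 2 by aryl migration to oxygen, and 2 from 1 by benzylation.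

**AB phenol.** Phenol 26 is cut at its hydroxyl back to aldehyde 24, and 24 at the bond between B1 and oxygen to phenol 19 and fluoro aldehyde 23. The formyl group of 23 activates the fluoride and later becomes the B6 hydroxyl. Phenol 19 comes from 17 and 16 in the same way as 4. Aldehyde 23 comes from fluoroarene 21 by formylation, and 21 from 20. The forward substitution asks a phenoxide with two ortho substituents to displace an ortho fluoride.

## Roads not taken

**Alternative 1:** Three hydroxyls (A1, C4 and E4) are cut back to formyl groups in trialdehyde A1, and one peracid treatment with methanolysis of the three formates gives triphenol A2.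
- Merits: every ether bond would be made next to an aldehyde acceptor, three auxiliaries are removed in one operation, and all protecting groups are benzyl, so one hydrogenolysis finishes. That last point is better than the chosen plan, which needs a separate Lewis-acid demethylation.
- Weak points: rings A and E would enter as 3,5-bis(benzyloxy)-4-fluorobenzaldehyde A3, whose fluoride is flanked by two benzyloxy groups. Rings B and D would have to be catechol-type nucleophiles whose two adjacent hydroxyls must be told apart. The D2–O–E bond would need a flanked phenoxide to attack a flanked fluoride. The pentaoxygenated ring D would still have to be made by stepwise oxidation. Three oxidations on one large electron-rich molecule risk partly converted mixtures.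
- Comparison: alternative 1 is more convergent at the end and cleaner in deprotection. The chosen plan sets against it that ring D and its hindered ether come from squaric acid without any substitution at a flanked aromatic carbon.

**Alternative 2:** Ring A is cut at a ring C–C bond to the acyclic triketide ester A4, a methyl 3,5-dioxohexanoate that carries the BCDE aryloxy group on C6. NaOMe would close ring A by attack of C6 on the ester carbonyl, and enolisation would give triol A5.
- Merits: the most C-nucleophilic ring is made last and never carried as a hindered nucleophile, so the doubly ortho-substituted phenoxide of step 11 is avoided. In this respect it is better than the chosen plan.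
- Weak points: C6 is the least acidic position of A4, and 3,5-dioxo esters prefer lactonisation through the C5 enol oxygen to C-acylation. The whole BCDE tetramer, including ring D and three of the four ethers, must still be built by other means, and A4 must be assembled on it.
- Comparison: the A–O–B ether is the one that ordinary fluoride displacement handles best, so ring construction is better spent on ring D. The chosen plan sets a well-known substitution and oxidation pair against the hindered-phenoxide problem.

**Alternative 3:** Both ether bonds at ring C are cut at once. In one pot, difluoride 28 would take up phenol 26 at the para fluoride and then the perbenzylated DE phenol A7 at the ortho fluoride, giving pentamer aldehyde A6.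
- Merits: two ether bonds in one flask and twelve benzyl ethers with no methyl ether, so the synthesis ends with hydrogenolysis alone. In step count at the end and in uniform protection it is better than the chosen plan.
- Weak points: A7 contains the D2–O–E ether and the five oxygens of ring D, and nothing in this plan makes them. They would have to come from arylation at a flanked oxygen on a ring oxidised stepwise. The one-pot sequence gives no chance to purify between two substitutions whose site selectivity is not absolute.
- Comparison: the chosen route uses the same two substitutions, run as steps 14 and 15 with isolation in between. What it sets against the cleaner deprotection is the source of the DE half: four steps from 5 to 15 that fix all five oxygens and the flanked ether.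

Key step: step 6

## Steps

Step 1
Reactants: 1 3,4,5-trihydroxybenzaldehyde
Product: 2 3,4,5-tris(benzyloxy)benzaldehyde
Conditions: BnBr, K2CO3, DMF, 60 °C (argon)
Reagents that add atoms: benzyl bromide, BrCc1ccccc1
Why: Williamson ether synthesis; the three phenoxides are alkylated on oxygen, the aldehyde is inert, and exclusion of air keeps the pyrogallol anion from oxidising before it is capped.

Step 2
Reactants: 2 3,4,5-tris(benzyloxy)benzaldehyde
Product: 4 3,4,5-tris(benzyloxy)phenol, via aryl formate 3 (not isolated)
Conditions: mCPBA, CH2Cl2, 0 °C to rt; aq. NaHCO3 wash; then Et3N (cat.), MeOH, rt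
Reagents that add atoms: 3-chloroperoxybenzoic acid (mCPBA), OOC(=O)c1cccc(Cl)c1
Why: Baeyer–Villiger oxidation of an electron-rich benzaldehyde (Dakin-type); the aryl group with a para alkoxy donor migrates in preference to hydride, and formate 3 is transesterified by methanol to phenol 4.

Step 3
Reactants: 5 squaric acid
Product: 6 squaric acid dichloride (3,4-dichlorocyclobut-3-ene-1,2-dione)
Conditions: (COCl)2, DMF (cat.), CH2Cl2, reflux
Reagents that add atoms: oxalyl chloride, ClC(=O)C(Cl)=O
Why: Conversion of a vinylogous carboxylic acid into its acid chloride by the chloroiminium species formed from oxalyl chloride and DMF; both hydroxyls are exchanged and the by-products are gases.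

Step 4
Reactants: 6 squaric acid dichloride; 4 3,4,5-tris(benzyloxy)phenol
Product: 8 3-(benzyloxy)-4-[3,4,5-tris(benzyloxy)phenoxy]cyclobut-3-ene-1,2-dione, via benzyl chlorosquarate 7 (not isolated)
Conditions: BnOH (1 equiv), i-Pr2NEt, CH2Cl2, −40 °C; then 4, i-Pr2NEt, −40 to 0 °C
Reagents that add atoms: benzyl alcohol, OCc1ccccc1
Why: Two vinylogous acyl substitutions (addition–elimination) in sequence; the first alkoxy group slows a second alcoholysis, and the remaining chloride of 7 is the best leaving group on the ring, so the phenoxide of 4 displaces it on oxygen.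

Step 5
Reactants: 8 3-(benzyloxy)-4-[3,4,5-tris(benzyloxy)phenoxy]cyclobut-3-ene-1,2-dione; 9 methyl vinyl ether
Product: 12 racemic 3-(benzyloxy)-4-methoxy-4-(1-methoxyethenyl)-2-[3,4,5-tris(benzyloxy)phenoxy]cyclobut-2-en-1-one, via 1-methoxyvinyllithium 10 (not isolated), via lithium cyclobutenolate 11 (not isolated)
Conditions: 9, t-BuLi, THF, −78 to 0 °C; then 8, THF, −78 °C; then MeOTf, −78 to −20 °C
Reagents that add atoms: methyl trifluoromethanesulfonate, COS(=O)(=O)C(F)(F)F
Why: 1,2-Addition of an α-alkoxyvinyllithium to a squarate diester, the usual entry to Moore substrates; 10 should attack the carbonyl that is the vinylogous ester of the weaker aryloxy donor (next to the benzyloxy carbon, away from the bulky aryl ether), and MeOTf caps alkoxide 11 cold, so the stereocentre is racemic and the later ring D has one free hydroxyl.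

Step 6
Reactants: 12 racemic 3-(benzyloxy)-4-methoxy-4-(1-methoxyethenyl)-2-[3,4,5-tris(benzyloxy)phenoxy]cyclobut-2-en-1-one
Product: 15 3-(benzyloxy)-4,5-dimethoxy-2-[3,4,5-tris(benzyloxy)phenoxy]phenol, via dienylketene 13 (not isolated), via cyclohexadienone 14 (not isolated)
Conditions: toluene (degassed, 0.01 M), 110 °C
Reagents that add atoms: none
Why: Moore rearrangement: heat opens cyclobutenone 12 by conrotatory 4π electrocyclic cleavage of the bond between the carbonyl carbon and the methoxy-bearing carbon, giving dienylketene 13. The closest known reaction type is the thermal rearrangement of squarate-derived 4-alkenyl-4-alkoxy (or 4-hydroxy) cyclobutenones to polyoxygenated phenols and hydroquinones. Ring D closes by a thermal 6π disrotatory electrocyclisation across the ketene, the central Z double bond and the methoxyvinyl group, which joins the ketene carbon (D1) to the vinyl CH2 (D6) as the only new skeletal bond. Dienone 14 then tautomerises irreversibly to phenol 15; no stereocentre is formed and that of 12 is erased. The selectivity needed is torquoselectivity: the methoxy group on the sp3 carbon, the stronger donor, should rotate outward, which turns the methoxyvinyl group inward and cis to the ketene, whereas the opposite rotation would give a ketene that cannot cyclise. The positions of the five oxygens are fixed in 12 and cannot scramble, because each carbon keeps its oxygen throughout. Since the oxygen on the quaternary carbon is a methyl ether, 15 has D1–OH as its only free hydroxyl and cannot be oxidised to a quinone on work-up. High dilution in degassed toluene should keep ketene 13 from being captured by nucleophiles or by product phenol.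

Step 7
Reactants: 16 2,4,6-trihydroxybenzaldehyde
Product: 17 2,4,6-tris(benzyloxy)benzaldehyde
Conditions: BnBr, K2CO3, DMF, 70 °C (argon)
Reagents that add atoms: benzyl bromide, BrCc1ccccc1
Why: Williamson ether synthesis; the formyl group lowers the C-nucleophilicity of the phloroglucinol ring so that O-alkylation prevails, and excess BnBr with heat brings over the two chelated ortho hydroxyls.

Step 8
Reactants: 17 2,4,6-tris(benzyloxy)benzaldehyde
Product: 19 2,4,6-tris(benzyloxy)phenol, via aryl formate 18 (not isolated)
Conditions: mCPBA, CH2Cl2, 0 °C to rt; aq. NaHCO3 wash; then Et3N (cat.), MeOH, rt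
Reagents that add atoms: 3-chloroperoxybenzoic acid (mCPBA), OOC(=O)c1cccc(Cl)c1
Why: Baeyer–Villiger (Dakin-type) oxidation; two ortho and one para alkoxy groups make aryl migration fast, and methanolysis of formate 18 frees phenol 19.

Step 9
Reactants: 20 5-fluorobenzene-1,3-diol
Product: 21 1,3-bis(benzyloxy)-5-fluorobenzene
Conditions: BnBr, K2CO3, acetone, reflux
Reagents that add atoms: benzyl bromide, BrCc1ccccc1
Why: Williamson ether synthesis on both phenols; the aryl fluoride has no acceptor and is not displaced by carbonate.

Step 10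
Reactants: 21 1,3-bis(benzyloxy)-5-fluorobenzene
Product: 23 2,4-bis(benzyloxy)-6-fluorobenzaldehyde, via iminium chloride 22 (not isolated)
Conditions: POCl3, DMF, 0 to 70 °C; then H2O
Reagents that add atoms: N,N-dimethylformamide, CN(C)C=O; water, O
Why: Vilsmeier–Haack formylation; attack ortho to one benzyloxy group and para to the other, next to the small fluorine, should be favoured over the position between the two benzyloxy groups, and hydrolysis of iminium salt 22 gives 23 with its fluoride ortho to the formyl group.

Step 11
Reactants: 19 2,4,6-tris(benzyloxy)phenol; 23 2,4-bis(benzyloxy)-6-fluorobenzaldehyde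
Product: 24 2,4-bis(benzyloxy)-6-[2,4,6-tris(benzyloxy)phenoxy]benzaldehyde
Conditions: Cs2CO3, DMF, 100 °C (argon)
Reagents that add atoms: none
Why: Nucleophilic aromatic substitution (addition–elimination); the ortho formyl group stabilises the Meisenheimer intermediate, the two benzyloxy groups are meta to the reacting carbon and do not oppose it, and the caesium phenoxide of 19 should be reactive enough despite its two ortho substituents.

Step 12
Reactants: 24 2,4-bis(benzyloxy)-6-[2,4,6-tris(benzyloxy)phenoxy]benzaldehyde
Product: 26 2,4-bis(benzyloxy)-6-[2,4,6-tris(benzyloxy)phenoxy]phenol, via AB aryl formate 25 (not isolated)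
Conditions: mCPBA, CH2Cl2, 0 °C to rt; aq. NaHCO3 wash; then Et3N (cat.), MeOH, rt
Reagents that add atoms: 3-chloroperoxybenzoic acid (mCPBA), OOC(=O)c1cccc(Cl)c1
Why: Baeyer–Villiger (Dakin-type) oxidation of a 2,4,6-trioxygenated benzaldehyde; aryl migration gives formate 25 and methanolysis gives phenol 26, whose new hydroxyl sits on B6.

Step 13
Reactants: 27 2,4-difluoro-6-hydroxybenzaldehyde
Product: 28 2-(benzyloxy)-4,6-difluorobenzaldehyde
Conditions: BnBr, K2CO3, DMF, rt
Reagents that add atoms: benzyl bromide, BrCc1ccccc1
Why: Williamson ether synthesis at room temperature, where the phenoxide of 27 is too weak a nucleophile to displace a fluoride of a second molecule.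

Step 14
Reactants: 26 2,4-bis(benzyloxy)-6-[2,4,6-tris(benzyloxy)phenoxy]phenol; 28 2-(benzyloxy)-4,6-difluorobenzaldehyde
Product: 29 2-(benzyloxy)-4-{2,4-bis(benzyloxy)-6-[2,4,6-tris(benzyloxy)phenoxy]phenoxy}-6-fluorobenzaldehyde
Conditions: K2CO3, DMF, 40 °C (argon)
Reagents that add atoms: none
Why: Nucleophilic aromatic substitution; both fluorides are activated by the formyl group, and the phenoxide of 26, substituted at both ortho positions, should take the unhindered para fluoride, the usual site for free phenoxides in dipolar aprotic solvent, leaving the ortho fluoride for step 15.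

Step 15
Reactants: 29 2-(benzyloxy)-4-{2,4-bis(benzyloxy)-6-[2,4,6-tris(benzyloxy)phenoxy]phenoxy}-6-fluorobenzaldehyde; 15 3-(benzyloxy)-4,5-dimethoxy-2-[3,4,5-tris(benzyloxy)phenoxy]phenol
Product: 30 2-(benzyloxy)-6-{3-(benzyloxy)-4,5-dimethoxy-2-[3,4,5-tris(benzyloxy)phenoxy]phenoxy}-4-{2,4-bis(benzyloxy)-6-[2,4,6-tris(benzyloxy)phenoxy]phenoxy}benzaldehyde
Conditions: Cs2CO3, DMF, 100 °C (argon)
Reagents that add atoms: none
Why: Nucleophilic aromatic substitution at the remaining fluoride ortho to the formyl group by the phenoxide of 15, which has one free hydroxyl flanked on one side only; the ring C donors are meta to the reacting carbon, so formyl activation should suffice at higher temperature.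

Step 16
Reactants: 30 pentamer aldehyde (name as in step 15)
Product: 32 2-(benzyloxy)-6-{3-(benzyloxy)-4,5-dimethoxy-2-[3,4,5-tris(benzyloxy)phenoxy]phenoxy}-4-{2,4-bis(benzyloxy)-6-[2,4,6-tris(benzyloxy)phenoxy]phenoxy}phenol, via pentamer aryl formate 31 (not isolated)
Conditions: mCPBA, CH2Cl2, 0 °C; aq. NaHCO3 wash; then Et3N (cat.), MeOH, rt
Reagents that add atoms: 3-chloroperoxybenzoic acid (mCPBA), OOC(=O)c1cccc(Cl)c1
Why: Baeyer–Villiger (Dakin-type) oxidation; the formyl group lies between two oxygenated carbons and para to a third, so aryl migration should outrun oxidation of the electron-rich rings at 0 °C with a small excess of peracid, and methanolysis of formate 31 gives 32.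

Step 17
Reactants: 32 pentamer phenol (name as in step 16)
Product: 33 ring D 4,5-di-O-methyl ether of pseudopentafuhalol D (D4 and D5 methoxy, eleven free hydroxyls)
Conditions: H2 (1 atm), Pd/C (10% palladium on carbon), THF/MeOH, rt
Reagents that add atoms: none
Why: Catalytic hydrogenolysis of the ten benzyl ethers under neutral conditions; diaryl and methyl ethers are untouched.

Step 18
Reactants: 33 ring D 4,5-di-O-methyl ether of pseudopentafuhalol D
Product: 34 pseudopentafuhalol D
Conditions: BBr3 (excess), CH2Cl2, −78 °C to rt (argon); then H2O, 0 °C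
Reagents that add atoms: none
Why: Lewis-acid cleavage of the two aryl methyl ethers through aryloxyboron intermediates; diaryl ether bonds are inert to BBr3, excess reagent covers the eleven free hydroxyls, and aqueous work-up under argon releases 34.

## Compound list

1 | 3,4,5-trihydroxybenzaldehyde | O=Cc1cc(O)c(O)c(O)c1 | starting material
2 | 3,4,5-tris(benzyloxy)benzaldehyde | O=Cc1cc(OCc2ccccc2)c(OCc2ccccc2)c(OCc2ccccc2)c1 | intermediate
3 | 3,4,5-tris(benzyloxy)phenyl formate | O=COc1cc(OCc2ccccc2)c(OCc2ccccc2)c(OCc2ccccc2)c1 | intermediate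
4 | 3,4,5-tris(benzyloxy)phenol | Oc1cc(OCc2ccccc2)c(OCc2ccccc2)c(OCc2ccccc2)c1 | intermediate
5 | squaric acid (3,4-dihydroxycyclobut-3-ene-1,2-dione) | OC1=C(O)C(=O)C1=O | starting material
6 | squaric acid dichloride (3,4-dichlorocyclobut-3-ene-1,2-dione) | ClC1=C(Cl)C(=O)C1=O | intermediate
7 | 3-(benzyloxy)-4-chlorocyclobut-3-ene-1,2-dione | ClC1=C(OCc2ccccc2)C(=O)C1=O | intermediate
8 | 3-(benzyloxy)-4-[3,4,5-tris(benzyloxy)phenoxy]cyclobut-3-ene-1,2-dione | O=C1C(=O)C(OCc2ccccc2)=C1Oc1cc(OCc2ccccc2)c(OCc2ccccc2)c(OCc2ccccc2)c1 | intermediate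
9 | methyl vinyl ether | COC=C | starting material
10 | 1-methoxyvinyllithium | [Li]C(=C)OC | intermediate
11 | lithium 2-(benzyloxy)-1-(1-methoxyethenyl)-4-oxo-3-[3,4,5-tris(benzyloxy)phenoxy]cyclobut-2-en-1-olate (racemic) | [Li]OC1(C(=C)OC)C(OCc2ccccc2)=C(Oc2cc(OCc3ccccc3)c(OCc3ccccc3)c(OCc3ccccc3)c2)C1=O | intermediate
12 | racemic 3-(benzyloxy)-4-methoxy-4-(1-methoxyethenyl)-2-[3,4,5-tris(benzyloxy)phenoxy]cyclobut-2-en-1-one | C=C(OC)C1(OC)C(OCc2ccccc2)=C(Oc2cc(OCc3ccccc3)c(OCc3ccccc3)c(OCc3ccccc3)c2)C1=O | intermediate
13 | (3Z)-3-(benzyloxy)-4,5-dimethoxy-2-[3,4,5-tris(benzyloxy)phenoxy]hexa-1,3,5-trien-1-one | O=C=C(Oc1cc(OCc2ccccc2)c(OCc2ccccc2)c(OCc2ccccc2)c1)/C(OCc1ccccc1)=C(/OC)C(OC)=C | intermediate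
14 | 3-(benzyloxy)-4,5-dimethoxy-2-[3,4,5-tris(benzyloxy)phenoxy]cyclohexa-2,4-dien-1-one | O=C1CC(OC)=C(OC)C(OCc2ccccc2)=C1Oc1cc(OCc2ccccc2)c(OCc2ccccc2)c(OCc2ccccc2)c1 | intermediate
15 | 3-(benzyloxy)-4,5-dimethoxy-2-[3,4,5-tris(benzyloxy)phenoxy]phenol | Oc1cc(OC)c(OC)c(OCc2ccccc2)c1Oc1cc(OCc2ccccc2)c(OCc2ccccc2)c(OCc2ccccc2)c1 | intermediate
16 | 2,4,6-trihydroxybenzaldehyde | O=Cc1c(O)cc(O)cc1O | starting material
17 | 2,4,6-tris(benzyloxy)benzaldehyde | O=Cc1c(OCc2ccccc2)cc(OCc2ccccc2)cc1OCc1ccccc1 | intermediate
18 | 2,4,6-tris(benzyloxy)phenyl formate | O=COc1c(OCc2ccccc2)cc(OCc2ccccc2)cc1OCc1ccccc1 | intermediate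
19 | 2,4,6-tris(benzyloxy)phenol | Oc1c(OCc2ccccc2)cc(OCc2ccccc2)cc1OCc1ccccc1 | intermediate
20 | 5-fluorobenzene-1,3-diol | Oc1cc(O)cc(F)c1 | starting material
21 | 1,3-bis(benzyloxy)-5-fluorobenzene | Fc1cc(OCc2ccccc2)cc(OCc2ccccc2)c1 | intermediate
22 | N-[2,4-bis(benzyloxy)-6-fluorobenzylidene]-N-methylmethanaminium chloride | C[N+](C)=Cc1c(F)cc(OCc2ccccc2)cc1OCc1ccccc1.[Cl-] | intermediate
23 | 2,4-bis(benzyloxy)-6-fluorobenzaldehyde | O=Cc1c(F)cc(OCc2ccccc2)cc1OCc1ccccc1 | intermediate
24 | 2,4-bis(benzyloxy)-6-[2,4,6-tris(benzyloxy)phenoxy]benzaldehyde | O=Cc1c(OCc2ccccc2)cc(OCc2ccccc2)cc1Oc1c(OCc2ccccc2)cc(OCc2ccccc2)cc1OCc1ccccc1 | intermediate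
25 | 2,4-bis(benzyloxy)-6-[2,4,6-tris(benzyloxy)phenoxy]phenyl formate | O=COc1c(OCc2ccccc2)cc(OCc2ccccc2)cc1Oc1c(OCc2ccccc2)cc(OCc2ccccc2)cc1OCc1ccccc1 | intermediate
26 | 2,4-bis(benzyloxy)-6-[2,4,6-tris(benzyloxy)phenoxy]phenol | Oc1c(OCc2ccccc2)cc(OCc2ccccc2)cc1Oc1c(OCc2ccccc2)cc(OCc2ccccc2)cc1OCc1ccccc1 | intermediate
27 | 2,4-difluoro-6-hydroxybenzaldehyde | O=Cc1c(O)cc(F)cc1F | starting material
28 | 2-(benzyloxy)-4,6-difluorobenzaldehyde | O=Cc1c(OCc2ccccc2)cc(F)cc1F | intermediate
29 | 2-(benzyloxy)-4-{2,4-bis(benzyloxy)-6-[2,4,6-tris(benzyloxy)phenoxy]phenoxy}-6-fluorobenzaldehyde | O=Cc1c(OCc2ccccc2)cc(Oc2c(OCc3ccccc3)cc(OCc3ccccc3)cc2Oc2c(OCc3ccccc3)cc(OCc3ccccc3)cc2OCc2ccccc2)cc1F | intermediate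
30 | 2-(benzyloxy)-6-{3-(benzyloxy)-4,5-dimethoxy-2-[3,4,5-tris(benzyloxy)phenoxy]phenoxy}-4-{2,4-bis(benzyloxy)-6-[2,4,6-tris(benzyloxy)phenoxy]phenoxy}benzaldehyde | O=Cc1c(OCc2ccccc2)cc(Oc2c(OCc3ccccc3)cc(OCc3ccccc3)cc2Oc2c(OCc3ccccc3)cc(OCc3ccccc3)cc2OCc2ccccc2)cc1Oc1cc(OC)c(OC)c(OCc2ccccc2)c1Oc1cc(OCc2ccccc2)c(OCc2ccccc2)c(OCc2ccccc2)c1 | intermediate
31 | 2-(benzyloxy)-6-{3-(benzyloxy)-4,5-dimethoxy-2-[3,4,5-tris(benzyloxy)phenoxy]phenoxy}-4-{2,4-bis(benzyloxy)-6-[2,4,6-tris(benzyloxy)phenoxy]phenoxy}phenyl formate | O=COc1c(OCc2ccccc2)cc(Oc2c(OCc3ccccc3)cc(OCc3ccccc3)cc2Oc2c(OCc3ccccc3)cc(OCc3ccccc3)cc2OCc2ccccc2)cc1Oc1cc(OC)c(OC)c(OCc2ccccc2)c1Oc1cc(OCc2ccccc2)c(OCc2ccccc2)c(OCc2ccccc2)c1 | intermediate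
32 | 2-(benzyloxy)-6-{3-(benzyloxy)-4,5-dimethoxy-2-[3,4,5-tris(benzyloxy)phenoxy]phenoxy}-4-{2,4-bis(benzyloxy)-6-[2,4,6-tris(benzyloxy)phenoxy]phenoxy}phenol | Oc1c(OCc2ccccc2)cc(Oc2c(OCc3ccccc3)cc(OCc3ccccc3)cc2Oc2c(OCc3ccccc3)cc(OCc3ccccc3)cc2OCc2ccccc2)cc1Oc1cc(OC)c(OC)c(OCc2ccccc2)c1Oc1cc(OCc2ccccc2)c(OCc2ccccc2)c(OCc2ccccc2)c1 | intermediate
33 | ring D 4,5-di-O-methyl ether of pseudopentafuhalol D | Oc1cc(O)c(Oc2cc(O)cc(O)c2Oc2cc(O)c(O)c(Oc3cc(OC)c(OC)c(O)c3Oc3cc(O)c(O)c(O)c3)c2)c(O)c1 | intermediate
34 | pseudopentafuhalol D | Oc1cc(O)c(Oc2cc(O)cc(O)c2Oc2cc(O)c(O)c(Oc3cc(O)c(O)c(O)c3Oc3cc(O)c(O)c(O)c3)c2)c(O)c1 | target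

## Step count and least certain steps

Total: 18 steps. Longest linear sequence: 9 steps (for example steps 7, 8, 11, 12, 14, 15, 16, 17, 18 from 16; the chains from 1 and from 20 are equally long).

**Step 6 (key step).** The most likely failure is diversion of the reactive species before ring closure. The enol ether of 12 may be hydrolysed by trace acid on handling, so that no 6π system remains. Ketene 13 may be captured or oligomerised if closure is slowed by the crowded, fully oxygenated triene. A lesser risk is inward rotation of the methoxy group. The fallback leaves the squarate and builds the same phenol by the classical ether route, setting out from 4.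
- 3-Hydroxy-4,5-dimethoxybenzaldehyde F1 is brominated next to its hydroxyl (Br2, NaOAc, AcOH; the site usually taken in meta-hydroxybenzaldehydes of this type) to 2-bromo-3-hydroxy-4,5-dimethoxybenzaldehyde F2.
- F2 is benzylated to 3-(benzyloxy)-2-bromo-4,5-dimethoxybenzaldehyde F3.
- An Ullmann ether coupling of F3 with 4 (CuI, N,N-dimethylglycine, Cs2CO3, dioxane, 100 °C) should give 3-(benzyloxy)-4,5-dimethoxy-2-[3,4,5-tris(benzyloxy)phenoxy]benzaldehyde F4.
- Baeyer–Villiger oxidation through 3-(benzyloxy)-4,5-dimethoxy-2-[3,4,5-tris(benzyloxy)phenoxy]phenyl formate F5 and methanolysis returns to the route at 15.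

**Step 5.** The most likely failure is loss of site selectivity in the addition, since the electronic difference between an aryloxy and a benzyloxy donor is modest; attack at the other carbonyl would place ring E on D3. Conjugate displacement of the aryloxide by 10 is a second risk. The same detour also covers a statistical outcome in step 4. It sets out from 6 and 4.
- Two equivalents of 4 with i-Pr2NEt give the symmetric diester 3,4-bis[3,4,5-tris(benzyloxy)phenoxy]cyclobut-3-ene-1,2-dione F6, whose two carbonyls are equivalent.
- Addition of 10 and capping with MeOTf give racemic 4-methoxy-4-(1-methoxyethenyl)-2,3-bis[3,4,5-tris(benzyloxy)phenoxy]cyclobut-2-en-1-one F7.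
- Benzyl alcohol with a catalytic amine base then exchanges only the aryloxy group on the β-carbon of the enone by addition–elimination; the α-aryloxy group has no such path. This returns to the route at 12 and gives back one equivalent of 4.

**Step 15.** The most likely failure is incomplete substitution. The fluoride of 29 is activated by a single formyl group that is crowded by two ortho substituents, and long heating of an electron-rich phenoxide with carbonate invites oxidative degradation. Any ortho attack in step 14 would also feed the wrong isomer into this step. The fallback removes both weaknesses by changing the halide and the mechanism, setting out from 26.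
- 2-Bromo-4-fluoro-6-hydroxybenzaldehyde F8 is benzylated to 2-(benzyloxy)-6-bromo-4-fluorobenzaldehyde F9.
- The para fluoride of F9 is the only halide open to addition–elimination, so 26 with K2CO3 in DMF should give 2-(benzyloxy)-6-bromo-4-{2,4-bis(benzyloxy)-6-[2,4,6-tris(benzyloxy)phenoxy]phenoxy}benzaldehyde F10 without positional ambiguity.
- A CuI-catalysed Ullmann coupling of F10 with 15 (N,N-dimethylglycine, Cs2CO3, dioxane, 100 °C) returns to the route at 30.

**Step 18.** The most likely failure is incomplete demethylation or degradation during the reaction. Eleven free hydroxyls consume reagent and make the boron-bound mixture heterogeneous in CH2Cl2, and HBr in contact with the phloroglucinol ring A may cause side reactions. The fallback sets out from 32 and omits step 17. BBr3 with pentamethylbenzene as a benzyl-cation scavenger (CH2Cl2, −78 to 0 °C) should cleave the ten benzyl and two methyl ethers in one homogeneous operation on the lipophilic substrate and return to the route at 34. It makes no new compound.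

## Further compounds

F1 | step 6 | 3-hydroxy-4,5-dimethoxybenzaldehyde | O=Cc1cc(O)c(OC)c(OC)c1
F2 | step 6 | 2-bromo-3-hydroxy-4,5-dimethoxybenzaldehyde | O=Cc1cc(OC)c(OC)c(O)c1Br
F3 | step 6 | 3-(benzyloxy)-2-bromo-4,5-dimethoxybenzaldehyde | O=Cc1cc(OC)c(OC)c(OCc2ccccc2)c1Br
F4 | step 6 | 3-(benzyloxy)-4,5-dimethoxy-2-[3,4,5-tris(benzyloxy)phenoxy]benzaldehyde | O=Cc1cc(OC)c(OC)c(OCc2ccccc2)c1Oc1cc(OCc2ccccc2)c(OCc2ccccc2)c(OCc2ccccc2)c1
F5 | step 6 | 3-(benzyloxy)-4,5-dimethoxy-2-[3,4,5-tris(benzyloxy)phenoxy]phenyl formate | O=COc1cc(OC)c(OC)c(OCc2ccccc2)c1Oc1cc(OCc2ccccc2)c(OCc2ccccc2)c(OCc2ccccc2)c1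
F6 | step 5 | 3,4-bis[3,4,5-tris(benzyloxy)phenoxy]cyclobut-3-ene-1,2-dione | O=C1C(=O)C(Oc2cc(OCc3ccccc3)c(OCc3ccccc3)c(OCc3ccccc3)c2)=C1Oc1cc(OCc2ccccc2)c(OCc2ccccc2)c(OCc2ccccc2)c1
F7 | step 5 | racemic 4-methoxy-4-(1-methoxyethenyl)-2,3-bis[3,4,5-tris(benzyloxy)phenoxy]cyclobut-2-en-1-one | C=C(OC)C1(OC)C(Oc2cc(OCc3ccccc3)c(OCc3ccccc3)c(OCc3ccccc3)c2)=C(Oc2cc(OCc3ccccc3)c(OCc3ccccc3)c(OCc3ccccc3)c2)C1=O
F8 | step 15 | 2-bromo-4-fluoro-6-hydroxybenzaldehyde | O=Cc1c(O)cc(F)cc1Br
F9 | step 15 | 2-(benzyloxy)-6-bromo-4-fluorobenzaldehyde | O=Cc1c(OCc2ccccc2)cc(F)cc1Br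
F10 | step 15 | 2-(benzyloxy)-6-bromo-4-{2,4-bis(benzyloxy)-6-[2,4,6-tris(benzyloxy)phenoxy]phenoxy}benzaldehyde | O=Cc1c(OCc2ccccc2)cc(Oc2c(OCc3ccccc3)cc(OCc3ccccc3)cc2Oc2c(OCc3ccccc3)cc(OCc3ccccc3)cc2OCc2ccccc2)cc1Br
F0 | step 18 | none | none
A1 | alternative 1 | pentamer trialdehyde (formyl at A1, C4 and E4, ten benzyl ethers) | O=Cc1cc(OCc2ccccc2)c(Oc2cc(OCc3ccccc3)cc(OCc3ccccc3)c2Oc2cc(OCc3ccccc3)c(C=O)c(Oc3cc(OCc4ccccc4)c(OCc4ccccc4)c(OCc4ccccc4)c3Oc3cc(OCc4ccccc4)c(C=O)c(OCc4ccccc4)c3)c2)c(OCc2ccccc2)c1
A2 | alternative 1 | pentamer triphenol (hydroxyl at A1, C4 and E4, ten benzyl ethers) | Oc1cc(OCc2ccccc2)c(Oc2cc(OCc3ccccc3)cc(OCc3ccccc3)c2Oc2cc(OCc3ccccc3)c(O)c(Oc3cc(OCc4ccccc4)c(OCc4ccccc4)c(OCc4ccccc4)c3Oc3cc(OCc4ccccc4)c(O)c(OCc4ccccc4)c3)c2)c(OCc2ccccc2)c1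
A3 | alternative 1 | 3,5-bis(benzyloxy)-4-fluorobenzaldehyde | O=Cc1cc(OCc2ccccc2)c(F)c(OCc2ccccc2)c1
A4 | alternative 2 | methyl 3,5-dioxo-6-(decabenzyl BCDE aryloxy)hexanoate | COC(=O)CC(=O)CC(=O)COc1cc(OCc2ccccc2)cc(OCc2ccccc2)c1Oc1cc(OCc2ccccc2)c(OCc2ccccc2)c(Oc2cc(OCc3ccccc3)c(OCc3ccccc3)c(OCc3ccccc3)c2Oc2cc(OCc3ccccc3)c(OCc3ccccc3)c(OCc3ccccc3)c2)c1
A5 | alternative 2 | decabenzyl pentamer with free ring A triol | Oc1cc(O)c(Oc2cc(OCc3ccccc3)cc(OCc3ccccc3)c2Oc2cc(OCc3ccccc3)c(OCc3ccccc3)c(Oc3cc(OCc4ccccc4)c(OCc4ccccc4)c(OCc4ccccc4)c3Oc3cc(OCc4ccccc4)c(OCc4ccccc4)c(OCc4ccccc4)c3)c2)c(O)c1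
A6 | alternative 3 | pentamer aldehyde (formyl at C4 of ring C, twelve benzyl ethers) | O=Cc1c(Oc2cc(OCc3ccccc3)c(OCc3ccccc3)c(OCc3ccccc3)c2Oc2cc(OCc3ccccc3)c(OCc3ccccc3)c(OCc3ccccc3)c2)cc(Oc2c(OCc3ccccc3)cc(OCc3ccccc3)cc2Oc2c(OCc3ccccc3)cc(OCc3ccccc3)cc2OCc2ccccc2)cc1OCc1ccccc1
A7 | alternative 3 | 3,4,5-tris(benzyloxy)-2-[3,4,5-tris(benzyloxy)phenoxy]phenol | Oc1cc(OCc2ccccc2)c(OCc2ccccc2)c(OCc2ccccc2)c1Oc1cc(OCc2ccccc2)c(OCc2ccccc2)c(OCc2ccccc2)c1
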